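**Easy step.** Begin by turning the percentages of the ash run into concentrations; the charges, readings and questions stand here.

| setting | ash | beta | eta | epsilon |
|---|---|---|---|---|
| substrate | 1.1 M | 0.80 M | 1.2 M | 2.0 M |
| free catalyst | 0.5 mol% | 0.5 mol% | 0.5 mol% | 0.5 mol% |
| remark | run made earlier |  |  |  |
| time |  | 30 h | 30 h | 30 h |

ash run (percent of the substrate charged)

| time / h | target / % | substrate / % |
|---|---|---|
| 1.33 | 1.0 | 97.8 |
| 2.50 | 3.1 | 97.1 |
| 4.00 | 5.3 | 95.2 |
| 8.00 | 9.9 | 89.2 |
| 15.0 | 17.7 | 81.6 |

(readings scatter by 0.5 percentage points)

1. [target] (only what is free in solution) at the end for beta, eta, epsilon, in this order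
2. the shape of the row from first to last (rises all the way / hardly changes / rises, then falls / falls, then rises / falls all the way)

- a reading or a percentage of target counts all its forms, free or not
- the concentration of target that is asked is that of its free form alone
- "hardly changes" means that all values lie within two and a half points (for a concentration: within two and a half percent of the largest)
- no earlier run changes the charge of free catalyst; that part of a forecast is a guess

**The puzzle.** Ash charged a c(free catalyst) of 0.00550 M, yet at 15.0 h it read a c(target) of 0.195 M. That is 35.5 times more than the catalyst, although the catalyst is what makes the target. The two numbers go together if a catalyst comes back after each round. Divide the target made by the catalyst charged and by the time, and you read 2.36 h⁻¹, the turnover rate (turnover frequency), target made per catalyst charged per hour, averaged up to that reading.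

**My reckoning.** Substrate still stood at 81.6% at that reading, so ash spans a narrow range of substrate, and I read no order in substrate from it. I commit to a plain rule, which is my guess: rate equals turnover rate times c(free catalyst) as charged, which takes the catalyst as the concentration that sets the order. Beta, eta and epsilon share the same loading, so each should reach 35.4% of its charge at 30 h. That is 0.283 M, 0.425 M and 0.708 M. These count every form of target, and ash reads no other way, so I take them as free target, at my own risk.

**The result.** The forecast gave 0.2 M, 0.41 M and 1 M, shape rises all the way, and warned: “the upper values are less certain”. The flasks end with 30.7%, 36.1% and 42.5% of target in its forms together, but free target is 0.0710 M, 0.0794 M and 0.0981 M, shape rises all the way. In epsilon that is less than my figure.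

    substrate + free catalyst ⇌ catalyst intermediate A (K = 7.22 M⁻¹, k = 6.95 M⁻¹ h⁻¹)
    catalyst intermediate A ⇌ catalyst intermediate B (K = 11.5, k = 9.34 h⁻¹)
    catalyst intermediate B → free catalyst + target (k = 7.74 h⁻¹)
    free catalyst → spent catalyst (k = 7.63 × 10⁻⁶ h⁻¹)
    crystals ⇌ target, rate k5*(cs5 - [target]) while solid is left; crystals form when [target] > cs5 (solubility = 0.0600 M, k = 0.686 h⁻¹)

**The ceiling.** Epsilon proves the reason: without the ceiling on dissolved target it ends at 0.849 M instead of 0.0981 M, the largest single effect. Crystals grow in proportion to the excess of c(target) over 0.060 M, so where making and crystal growth balance, free target stands near that value plus the making rate divided by 0.686 h⁻¹. In epsilon the turnover rate times the charged catalyst makes 0.0236 M h⁻¹, and the sum gives 0.0944 M, against 0.0981 M. In beta the same sum gives 0.0738 M, against 0.0710 M.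

The data are calculated with made-up constants; the scatter is artificial.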